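**Retrosynthetic overview**
1. Target 17 ⇐ acetylation of the hindered 6β-OH of 15 ⇐ selective 7-O-isovalerylation of the trans-diaxial 6β,7α-diol acid 13.
2. 13 ⇐ α-face reduction of the C6 ketone of ketol 12 ⇐ α-face hydroxylation at C7 of the 6,8(9)-dienolate of β,γ-enone 10 ⇐ deconjugation of enone 8 ⇐ allylic C6 oxidation of diene acid 7.
3. 7 ⇐ E1 loss of the 8α-acetate from acid 6 ⇐ C15 oxidation of allylic alcohol 4 ⇐ diacetate 3.
4. Key disconnection: the C15–O bond and the 13E olefin of 3 come from a [3,3]-sigmatropic allylic acetate transposition of sclareol diacetate 2.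
5. Rings: none is built; rings A and B (with C5 and C10) are bought in (−)-sclareol 1, whose angular methyl groups then set C7 and C6; order of events: side chain first, then ring B.

Assumption: the target is read as (5S,6S,7S,10S,13E)-6β-acetoxy-7α-(3-methylbutanoyloxy)labda-8,13-dien-15-oic acid (labdane numbering used throughout); simple acylating and oxidising reagents are named with SMILES at their step and carry no compound number.

**Step 1**
Reactants: 1 (−)-sclareol, (13R)-labd-14-ene-8α,13-diol
Product: 2 sclareol diacetate, (13R)-labd-14-ene-8α,13-diyl diacetate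
Conditions: AcCl, PhNMe2, CH2Cl2, 0 °C → rt
Reagents that add atoms: acetyl chloride, CC(=O)Cl
Why: O-acylation with acetyl chloride and the weak base PhNMe2 esterifies both tertiary hydroxyls without ionising the tertiary allylic C13–O bond, and no stereocentre is touched.

**Step 2**
Reactants: 2 sclareol diacetate
Product: 3 (13E)-labd-13-ene-8α,15-diyl diacetate
Conditions: PdCl2(MeCN)2 (5 mol %), THF, rt
Reagents that add atoms: none
Why: The divalent-palladium-catalysed [3,3]-sigmatropic rearrangement of the tertiary allylic acetate (Overman-type allylic ester transposition) forms the C15–O bond and the C13=C14 bond through a chair-like cyclic acetoxonium with the C12 chain equatorial, so the 13E isomer predominates (the minor 13Z isomer is removed by chromatography after step 3) and the unneeded C13 stereocentre disappears.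

**Step 3**
Reactants: 3 (13E)-labd-13-ene-8α,15-diyl diacetate
Product: 4 (13E)-8α-acetoxylabd-13-en-15-ol
Conditions: K2CO3 (0.5 equiv), MeOH, 0 °C → rt
Reagents that add atoms: none
Why: Base-catalysed transesterification (methanolysis) removes the unhindered primary allylic acetate far faster than the tertiary 8α-acetate, and no stereocentre is involved.

**Step 4**
Reactants: 4 (13E)-8α-acetoxylabd-13-en-15-ol
Product: 6 (13E)-8α-acetoxylabd-13-en-15-oic acid, via enal 5 (not isolated)
Conditions: TEMPO (0.1 equiv), PhI(OAc)2 (1.2 equiv), CH2Cl2, rt; then t-BuOH/H2O, 2-methyl-2-butene, NaH2PO4, NaClO2, 0 °C → rt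
Reagents that add atoms: sodium chlorite, [Na+].[O-]Cl=O
Why: Oxoammonium (TEMPO) oxidation of the allylic alcohol stops at enal 5, which the Pinnick chlorite oxidation converts in the same flask into the acid without touching the 13E geometry or the tertiary acetate.

**Step 5**
Reactants: 6 (13E)-8α-acetoxylabd-13-en-15-oic acid
Product: 7 (13E)-labda-7,13-dien-15-oic acid
Conditions: p-TsOH·H2O (0.1 equiv), toluene, 80 °C, stopped when 6 and the 8(17)-isomer are consumed
Reagents that add atoms: none
Why: Acid-catalysed E1 elimination of the tertiary acetate goes through the C8 cation, which loses the axial, unhindered 7α-H fastest to give the trisubstituted 7-ene, while exocyclic 8(17)-olefin is re-protonated and funnelled to 7 and the minor tetrasubstituted 8(9)-isomer is separated on AgNO3-impregnated silica, C5, C9 and C10 being unchanged.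

**Step 6**
Reactants: 7 (13E)-labda-7,13-dien-15-oic acid
Product: 8 (13E)-6-oxolabda-7,13-dien-15-oic acid
Conditions: CrO3 (15 equiv), 3,5-dimethylpyrazole (15 equiv), CH2Cl2, −20 °C
Reagents that add atoms: chromium trioxide, O=[Cr](=O)=O
Why: Allylic oxidation with hexavalent chromium (CrO3–dimethylpyrazole, Salmond conditions) converts the only allylic ring methylene, C6, into the conjugated enone, the electron-poor side-chain enoic acid being inert.

**Step 7**
Reactants: 8 (13E)-6-oxolabda-7,13-dien-15-oic acid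
Product: 10 (13E)-6-oxolabda-8,13-dien-15-oic acid, via dipotassium dienolate 9 (not isolated)
Conditions: KOtBu (4 equiv), t-BuOH/THF, rt, 1 h; then poured into cold 10% aq. AcOH
Reagents that add atoms: none
Why: Reversible deprotonation gives the thermodynamic, fully substituted 6,8(9)-dienolate 9 (loss of the axial 9α-H) and kinetic α-protonation at C7 on inverse acidic quench delivers the deconjugated β,γ-enone (Ringold–Malhotra deconjugation), the carboxylate form protecting the side-chain enoate from isomerisation and C5 staying trans (5α-H).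

**Step 8**
Reactants: 10 (13E)-6-oxolabda-8,13-dien-15-oic acid
Product: 12 (13E)-7α-hydroxy-6-oxolabda-8,13-dien-15-oic acid, via dilithium dienolate 11 (not isolated)
Conditions: LiN(SiMe3)2 (2.3 equiv), THF, −78 °C; MoO(O2)2·pyridine·HMPA (MoOPH, 1.5 equiv), −78 → −30 °C; aq. Na2SO3, then 1 M HCl (pH 3)
Reagents that add atoms: MoOPH, MoO(O2)2·pyridine·HMPA, O=[Mo]12(OO1)OO2.c1ccncc1.CN(C)P(=O)(N(C)C)N(C)C
Why: Kinetic deprotonation of the doubly activated C7–H gives dienolate 11, which the bulky achiral peroxide of hexavalent molybdenum (Vedejs enolate hydroxylation) oxygenates at the α-carbon C7 from the α face, axial and anti to the 10β-methyl, so 7S (7α-OH) is set by the sclareol-derived C10 centre.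

**Step 9**
Reactants: 12 (13E)-7α-hydroxy-6-oxolabda-8,13-dien-15-oic acid
Product: 13 (13E)-6β,7α-dihydroxylabda-8,13-dien-15-oic acid
Conditions: NaBH4 (3 equiv), CeCl3·7H2O (1.2 equiv), MeOH, −40 → 0 °C (crude 12 used directly)
Reagents that add atoms: none
Why: Luche-type borohydride reduction delivers hydride to the C6 ketone from the α face because the β face is blocked by the syn-axial 4β- and 10β-methyl groups, giving the axial 6β-alcohol (6S) and hence the trans-diaxial 6β,7α-diol.

**Step 10**
Reactants: 13 (13E)-6β,7α-dihydroxylabda-8,13-dien-15-oic acid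
Product: 15 (13E)-6β-hydroxy-7α-(3-methylbutanoyloxy)labda-8,13-dien-15-oic acid, via C15 isovaleric mixed anhydride 14 (not isolated)
Conditions: (Me2CHCH2CO)2O (3 equiv), DMAP (0.2 equiv), pyridine, CH2Cl2, 0 °C → rt; then THF/sat. aq. NaHCO3, rt; 1 M HCl (pH 3)
Reagents that add atoms: 3-methylbutanoic anhydride, CC(C)CC(=O)OC(=O)CC(C)C
Why: DMAP-catalysed acyl transfer esterifies only the accessible allylic 7α-hydroxyl, the 6β-hydroxyl being shielded by two syn-axial methyls, and the transient mixed anhydride 14 at C15 is hydrolysed by aqueous bicarbonate without touching the new ester.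

**Step 11**
Reactants: 15 (13E)-6β-hydroxy-7α-(3-methylbutanoyloxy)labda-8,13-dien-15-oic acid
Product: 17 (13E)-6β-acetoxy-7α-(3-methylbutanoyloxy)labda-8,13-dien-15-oic acid, via C15 acetic mixed anhydride 16 (not isolated)
Conditions: Ac2O (10 equiv), DMAP (1 equiv), pyridine, 60 °C; then THF/sat. aq. NaHCO3, rt; 1 M HCl (pH 3)
Reagents that add atoms: acetic anhydride, CC(=O)OC(C)=O
Why: Forcing DMAP-mediated acetylation esterifies the hindered axial 6β-hydroxyl with retention (acyl migration is geometrically impossible across the trans-diaxial 6β,7α pair) and bicarbonate hydrolysis of mixed anhydride 16 releases the target acid.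

**Compound list**
1 | (−)-sclareol, (5S,8R,9R,10S,13R)-labd-14-ene-8α,13-diol | C1C[C@@](C)(O)[C@H](CC[C@@](C)(O)C=C)[C@@]2(C)CCCC(C)(C)[C@H]12 | starting material
2 | sclareol diacetate, (13R)-labd-14-ene-8α,13-diyl diacetate | C1C[C@@](C)(OC(C)=O)[C@H](CC[C@@](C)(OC(C)=O)C=C)[C@@]2(C)CCCC(C)(C)[C@H]12 | intermediate
3 | (13E)-labd-13-ene-8α,15-diyl diacetate | C1C[C@@](C)(OC(C)=O)[C@H](CC/C(C)=C/COC(C)=O)[C@@]2(C)CCCC(C)(C)[C@H]12 | intermediate
4 | (13E)-8α-acetoxylabd-13-en-15-ol | C1C[C@@](C)(OC(C)=O)[C@H](CC/C(C)=C/CO)[C@@]2(C)CCCC(C)(C)[C@H]12 | intermediate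
5 | (13E)-8α-acetoxylabd-13-en-15-al (enal) | C1C[C@@](C)(OC(C)=O)[C@H](CC/C(C)=C/C=O)[C@@]2(C)CCCC(C)(C)[C@H]12 | intermediate (not isolated)
6 | (13E)-8α-acetoxylabd-13-en-15-oic acid | C1C[C@@](C)(OC(C)=O)[C@H](CC/C(C)=C/C(=O)O)[C@@]2(C)CCCC(C)(C)[C@H]12 | intermediate
7 | (13E)-labda-7,13-dien-15-oic acid (9α-H) | C1C=C(C)[C@H](CC/C(C)=C/C(=O)O)[C@@]2(C)CCCC(C)(C)[C@H]12 | intermediate
8 | (13E)-6-oxolabda-7,13-dien-15-oic acid | O=C1C=C(C)[C@H](CC/C(C)=C/C(=O)O)[C@@]2(C)CCCC(C)(C)[C@H]12 | intermediate
9 | dipotassium (13E)-6-oxidolabda-6,8,13-trien-15-oate (thermodynamic dienolate) | [K+].[K+].[O-]C1=CC(C)=C(CC/C(C)=C/C(=O)[O-])[C@@]2(C)CCCC(C)(C)[C@H]12 | intermediate (not isolated)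
10 | (13E)-6-oxolabda-8,13-dien-15-oic acid | O=C1CC(C)=C(CC/C(C)=C/C(=O)O)[C@@]2(C)CCCC(C)(C)[C@H]12 | intermediate
11 | dilithium (13E)-6-oxidolabda-6,8,13-trien-15-oate | [Li+].[Li+].[O-]C1=CC(C)=C(CC/C(C)=C/C(=O)[O-])[C@@]2(C)CCCC(C)(C)[C@H]12 | intermediate (not isolated)
12 | (13E)-7α-hydroxy-6-oxolabda-8,13-dien-15-oic acid | O=C1[C@@H](O)C(C)=C(CC/C(C)=C/C(=O)O)[C@@]2(C)CCCC(C)(C)[C@H]12 | intermediate
13 | (13E)-6β,7α-dihydroxylabda-8,13-dien-15-oic acid | O[C@@H]1[C@@H](O)C(C)=C(CC/C(C)=C/C(=O)O)[C@@]2(C)CCCC(C)(C)[C@H]12 | intermediate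
14 | mixed anhydride of 15 (at C15) with 3-methylbutanoic acid | O[C@@H]1[C@@H](OC(=O)CC(C)C)C(C)=C(CC/C(C)=C/C(=O)OC(=O)CC(C)C)[C@@]2(C)CCCC(C)(C)[C@H]12 | intermediate (not isolated)
15 | (13E)-6β-hydroxy-7α-(3-methylbutanoyloxy)labda-8,13-dien-15-oic acid | O[C@@H]1[C@@H](OC(=O)CC(C)C)C(C)=C(CC/C(C)=C/C(=O)O)[C@@]2(C)CCCC(C)(C)[C@H]12 | intermediate
16 | mixed anhydride of 17 (at C15) with acetic acid | CC(=O)O[C@@H]1[C@@H](OC(=O)CC(C)C)C(C)=C(CC/C(C)=C/C(=O)OC(C)=O)[C@@]2(C)CCCC(C)(C)[C@H]12 | intermediate (not isolated)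
17 | (5S,6S,7S,10S,13E)-6β-acetoxy-7α-(3-methylbutanoyloxy)labda-8,13-dien-15-oic acid, CNP0328312.2 | CC(=O)O[C@@H]1[C@@H](OC(=O)CC(C)C)C(C)=C(CC/C(C)=C/C(=O)O)[C@@]2(C)CCCC(C)(C)[C@H]12 | target

**Totals**
Total step count: 11.
Longest linear sequence: 11 steps (1 → 17, fully linear).

**Three steps most likely to fail**

Step 5. The acid-mediated elimination may give too much of the tetrasubstituted 8(9)-olefin or stall at the exocyclic olefin. The fallback separates elimination from positional control. Starting from 6, thermal syn-elimination of the tertiary acetate (2,4,6-collidine, reflux) gives mainly (13E)-labda-8(17),13-dien-15-oic acid F1, because methyl hydrogens reach the cyclic transition state most easily. A rhodium hydride isomerisation (RhCl3·3H2O cat., EtOH/H2O, 70 °C) then moves the exocyclic double bond to the trisubstituted ring position via the less hindered C7–H and stops there, coming back to the route at 7.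

Step 7. The deconjugation relies on the 8(9)-dienolate being the thermodynamic one and on C5 surviving KOtBu. The fallback avoids a free metal enolate. Starting from 8, soft enolisation (Me3SiCl, NaI, Et3N, MeCN, rt) silylates the acid as well and gives the thermodynamic dienol ether trimethylsilyl (13E)-6-(trimethylsilyloxy)labda-6,8,13-trien-15-oate F2. Fluoride-triggered protodesilylation in the presence of acid (TBAF, AcOH, THF, −78 °C) protonates C7 kinetically and cleaves the silyl ester, coming back to the route at 10.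

Step 8. Hydroxylation of the dianion with MoOPH can stall or over-oxidise, and ketol 12 is base-sensitive (acyloin shift to the conjugated 6-hydroxy-7-ketone). The fallback changes from enolate oxygenation to osmylation of a neutral enol ether. Starting from 10, the same C7 enolate is trapped (LiN(SiMe3)2, then Et3SiCl, THF, −78 °C) as triethylsilyl (13E)-6-(triethylsilyloxy)labda-6,8,13-trien-15-oate F3. OsO4 (cat.) with NMO in acetone/H2O at 0 °C adds in a [3+2] sense to the electron-rich, least hindered C6=C7 bond from the α face, and mild acidic work-up removes both silyl groups and gives 12, where the route is rejoined.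

**Further compounds**
F1 | step 5 | (13E)-labda-8(17),13-dien-15-oic acid | C1CC(=C)[C@H](CC/C(C)=C/C(=O)O)[C@@]2(C)CCCC(C)(C)[C@H]12
F2 | step 7 | trimethylsilyl (13E)-6-(trimethylsilyloxy)labda-6,8,13-trien-15-oate | C[Si](C)(C)OC1=CC(C)=C(CC/C(C)=C/C(=O)O[Si](C)(C)C)[C@@]2(C)CCCC(C)(C)[C@H]12
F3 | step 8 | triethylsilyl (13E)-6-(triethylsilyloxy)labda-6,8,13-trien-15-oate | CC[Si](CC)(CC)OC1=CC(C)=C(CC/C(C)=C/C(=O)O[Si](CC)(CC)CC)[C@@]2(C)CCCC(C)(C)[C@H]12
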